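**Retrosynthetic overview**
- The target is a (2S)-flavan. Ring C has plain CH2 groups at C3 and C4 and a single stereocentre, C2, bonded to O1 and ring B. The C3–C4 bond can therefore be made as a C3=C4 alkene by ring-closing metathesis and saturated afterwards.
- The metathesis precursor 17 is an ortho-vinylphenyl (S)-1-arylallyl ether. Its O1–C2 bond and configuration come from an iridium-catalysed asymmetric allylic etherification of vinylphenol 11 with cinnamyl carbonate 16. The vinyl group is installed before the stereocentre, so no strong base meets the chiral ether.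
- Ring A piece 11 comes from 1,3-dimethoxybenzene: C2 lithiation and prenylation, E-selective SeO2 hydroxylation, silylation, mono-demethylation, ortho-formylation, methylenation. Ring B piece 16 comes from 2,4-dihydroxybenzaldehyde: silylation, Wittig, reduction, carbonate.
- Rings A and B are bought as arenes. Ring C is the only ring formed (step 12), followed by diimide reduction of C3=C4 and fluoride desilylation.

Key step: step 12

Assumption: L is the (Sa,Sc,Sc) phosphoramidite from 1,1'-binaphthalene-2,2'-diol and bis[1-(2-methoxyphenyl)ethyl]amine. By the usual sense of induction of this catalyst family with (E)-3-arylallyl carbonates it is expected to give the (S)-ether; if the opposite sense is found, the enantiomeric ligand is used and nothing else changes.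

**Step 1**
Reactants: 1 1,3-dimethoxybenzene; 2 1-bromo-3-methylbut-2-ene (prenyl bromide)
Product: 4 1,3-dimethoxy-2-(3-methylbut-2-enyl)benzene, via 2,6-dimethoxyphenyllithium 3 (not isolated)
Conditions: n-BuLi, THF, 0 °C to rt; then CuBr·SMe2 (5 mol%), 2, −20 °C to rt
Reagents that add atoms: none
Why: Directed ortho-metalation, in which both methoxy groups steer n-BuLi to C2, followed by copper-catalysed SN2 displacement of the primary allylic bromide at its unsubstituted terminus.

**Step 2**
Reactants: 4 1,3-dimethoxy-2-(3-methylbut-2-enyl)benzene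
Product: 6 (E)-4-(2,6-dimethoxyphenyl)-2-methylbut-2-en-1-ol, via over-oxidised (E)-enal 5 (not isolated)
Conditions: SeO2 (0.5 equiv), t-BuOOH (3 equiv), salicylic acid (10 mol%), CH2Cl2, rt; then NaBH4, MeOH, 0 °C
Reagents that add atoms: tert-butyl hydroperoxide, CC(C)(C)OO (supplies the hydroxyl oxygen, relayed by SeO2, O=[Se]=O)
Why: SeO2 allylic hydroxylation (ene reaction, then [2,3]-sigmatropic shift) attacks the methyl group trans to the benzylic chain on the more substituted alkene carbon, which fixes the E geometry, and NaBH4 returns any enal 5 to alcohol 6.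

**Step 3**
Reactants: 6 (E)-4-(2,6-dimethoxyphenyl)-2-methylbut-2-en-1-ol
Product: 7 (E)-[4-(2,6-dimethoxyphenyl)-2-methylbut-2-enyloxy]triisopropylsilane
Conditions: i-Pr3SiCl, imidazole, DMF, rt
Reagents that add atoms: triisopropylsilyl chloride, CC(C)[Si](Cl)(C(C)C)C(C)C
Why: Silylation of the primary allylic alcohol, with the triisopropylsilyl ether chosen because it should withstand the hot thiolate of step 4 and every later basic step yet is removed by fluoride at the end.

**Step 4**
Reactants: 7 (E)-[4-(2,6-dimethoxyphenyl)-2-methylbut-2-enyloxy]triisopropylsilane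
Product: 8 3-methoxy-2-[(E)-3-methyl-4-(triisopropylsilyloxy)but-2-enyl]phenol
Conditions: NaSEt (3 equiv), DMF, 120 °C; then 1 M HCl, 0 °C
Reagents that add atoms: none
Why: SN2 demethylation of an aryl methyl ether by thiolate, where the two methoxy groups are equivalent and the phenoxide formed resists a second demethylation, so the mono-phenol should result.

**Step 5**
Reactants: 8 3-methoxy-2-[(E)-3-methyl-4-(triisopropylsilyloxy)but-2-enyl]phenol
Product: 10 2-hydroxy-4-methoxy-3-[(E)-3-methyl-4-(triisopropylsilyloxy)but-2-enyl]benzaldehyde, via salicyl alcohol magnesium salt 9 (not isolated)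
Conditions: MgCl2, Et3N, (CH2O)n, MeCN, reflux; then 1 M HCl, 0 °C
Reagents that add atoms: formaldehyde (as paraformaldehyde), C=O
Why: Magnesium-mediated ortho-formylation of a phenol, in which the ArOMgCl phenoxide delivers formaldehyde to the only free ortho position (C6, para to OMe) and the salicyl alcohol 9 is oxidised in the flask by hydride transfer to a second formaldehyde.

**Step 6**
Reactants: 10 2-hydroxy-4-methoxy-3-[(E)-3-methyl-4-(triisopropylsilyloxy)but-2-enyl]benzaldehyde
Product: 11 6-ethenyl-3-methoxy-2-[(E)-3-methyl-4-(triisopropylsilyloxy)but-2-enyl]phenol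
Conditions: Ph3PCH3Br (2.6 equiv), KOtBu (2.5 equiv), THF, 0 °C to rt; aq NH4Cl; stored cold over BHT
Reagents that add atoms: methyltriphenylphosphonium bromide, C[P+](c1ccccc1)(c1ccccc1)c1ccccc1.[Br-]
Why: Wittig methylenation, in which excess ylide first deprotonates the phenol and then turns the aldehyde into the terminal vinyl group whose inner carbon becomes C4.

**Step 7**
Reactants: 12 2,4-dihydroxybenzaldehyde
Product: 13 2,4-bis(tert-butyldimethylsilyloxy)benzaldehyde
Conditions: t-BuMe2SiCl (2.5 equiv), imidazole, DMF, rt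
Reagents that add atoms: tert-butyldimethylsilyl chloride, CC(C)(C)[Si](C)(C)Cl
Why: Silylation of both phenols masks them for the following steps and allows their removal by fluoride without acid or hydrogenolysis.

**Step 8**
Reactants: 13 2,4-bis(tert-butyldimethylsilyloxy)benzaldehyde
Product: 14 methyl (E)-3-[2,4-bis(tert-butyldimethylsilyloxy)phenyl]prop-2-enoate
Conditions: Ph3P=CHCO2Me, toluene, 60 °C
Reagents that add atoms: methyl (triphenylphosphoranylidene)acetate, COC(=O)C=P(c1ccccc1)(c1ccccc1)c1ccccc1
Why: Wittig olefination with a stabilised ylide, which should give the E cinnamate.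

**Step 9**
Reactants: 14 methyl (E)-3-[2,4-bis(tert-butyldimethylsilyloxy)phenyl]prop-2-enoate
Product: 15 (E)-3-[2,4-bis(tert-butyldimethylsilyloxy)phenyl]prop-2-en-1-ol
Conditions: i-Bu2AlH (2.5 equiv), CH2Cl2, −78 °C; aq potassium sodium tartrate
Reagents that add atoms: none
Why: 1,2-Reduction of the enoate by i-Bu2AlH at low temperature gives the allylic alcohol without conjugate reduction and leaves the aryl silyl ethers alone.

**Step 10**
Reactants: 15 (E)-3-[2,4-bis(tert-butyldimethylsilyloxy)phenyl]prop-2-en-1-ol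
Product: 16 (E)-3-[2,4-bis(tert-butyldimethylsilyloxy)phenyl]prop-2-enyl methyl carbonate
Conditions: ClCO2Me, pyridine, CH2Cl2, 0 °C; Et3N-washed silica
Reagents that add atoms: methyl chloroformate, COC(=O)Cl
Why: O-Acylation with a chloroformate gives the linear allylic carbonate that serves as the ionisable leaving group for iridium catalysis.

**Step 11**
Reactants: 11 6-ethenyl-3-methoxy-2-[(E)-3-methyl-4-(triisopropylsilyloxy)but-2-enyl]phenol; 16 (E)-3-[2,4-bis(tert-butyldimethylsilyloxy)phenyl]prop-2-enyl methyl carbonate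
Product: 17 (S)-1-ethenyl-4-methoxy-2-{1-[2,4-bis(tert-butyldimethylsilyloxy)phenyl]prop-2-enyloxy}-3-[(E)-3-methyl-4-(triisopropylsilyloxy)but-2-enyl]benzene
Conditions: [Ir(cod)Cl]2 (2 mol%), L (4 mol%), pre-activated with n-PrNH2 (THF, 50 °C, then evaporated); K3PO4 (20 mol%), THF, rt, dark
Reagents that add atoms: none
Why: Iridium-catalysed asymmetric allylic etherification, in which the cyclometalated iridium–phosphoramidite complex ionises the carbonate with loss of CO2 and the phenoxide of 11 attacks the aryl-bearing allyl terminus on the face left open by the ligand, giving the branched ether with C2 set as S under catalyst control; the vinylphenol is used in place of the salicylaldehyde because an electron-poor, chelating phenoxide is a weaker nucleophile and a better leaving group, and L is chosen for its tolerance of ortho-substituted cinnamyl electrophiles.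

**Step 12**
Reactants: 17 (S)-ortho-vinylphenyl 1-arylallyl ether
Product: 18 (S)-2-[2,4-bis(tert-butyldimethylsilyloxy)phenyl]-7-methoxy-8-[(E)-3-methyl-4-(triisopropylsilyloxy)but-2-enyl]-2H-chromene
Conditions: second-generation Grubbs catalyst RuCl2(=CHPh)(H2IMes)(PCy3) (5 mol%), 1,4-benzoquinone (10 mol%), CH2Cl2 (5 mM), 30 °C, argon sweep, dark; ethyl vinyl ether quench; basic alumina plug, used at once
Reagents that add atoms: none
Why: The Ru=CHPh alkylidene exchanges onto one terminal vinyl group, the new alkylidene adds to the other terminal alkene in a [2+2] cycloaddition, and cycloreversion of the ruthenacyclobutane releases the C3=C4 alkene and a Ru=CH2 species that carries the chain, with ethene lost. This is the known ring-closing metathesis of 2-vinylphenyl allyl ethers to 2H-chromenes. Ring C closes as a six-membered ring by joining the inner CH of the ring A vinyl group (C4) to the inner CH of the allyl ether (C3). No stereocentre is made; C2 and its C–O bond, set in step 11, are spectators. The step needs the two monosubstituted alkenes to react in preference to the trisubstituted side-chain alkene, whose coupling with the allyl-ether vinyl would give a seven-membered 2,5-dihydro-1-benzoxepine; the far lower metathesis reactivity of a trisubstituted alkene and the faster six-ring closure should secure this. Benzoquinone suppresses Ru–H migration of the allyl-ether double bond, and low temperature and darkness guard against electrocyclic ring opening of the chromene, which would racemise C2.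

**Step 13**
Reactants: 18 (S)-2-aryl-7-methoxy-8-(silyloxyprenyl)-2H-chromene
Product: 19 (S)-2-[2,4-bis(tert-butyldimethylsilyloxy)phenyl]-7-methoxy-8-[(E)-3-methyl-4-(triisopropylsilyloxy)but-2-enyl]chromane
Conditions: 2-nitrobenzenesulfonylhydrazide (in portions), Et3N, CH2Cl2, rt, dark
Reagents that add atoms: none
Why: Diimide, released from the sulfonylhydrazide by base at room temperature, transfers two hydrogens in a concerted syn fashion and should react faster with the cis-disubstituted, conjugated C3=C4 bond than with the hindered trisubstituted side-chain alkene, while the absence of metal and acid leaves the benzylic C2–O bond and the S configuration intact.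

**Step 14**
Reactants: 19 (S)-tris-silylated flavan
Product: 20 morusyunnansin E, (S)-4-{8-[(E)-4-hydroxy-3-methylbut-2-enyl]-7-methoxychroman-2-yl}benzene-1,3-diol
Conditions: Bu4NF, AcOH (1:1, 4 equiv), THF, 0 °C to rt, argon
Reagents that add atoms: none
Why: Fluoride cleaves the two aryl silyl ethers and the primary silyl ether through pentacoordinate silicon, and the acetic acid buffer keeps the freed phenols protonated so that a 4'-phenoxide cannot open ring C through a para-quinone methide and erode C2.

**Compound list**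
1 | 1,3-dimethoxybenzene | COc1cccc(OC)c1 | starting material
2 | 1-bromo-3-methylbut-2-ene (prenyl bromide) | CC(C)=CCBr | starting material
3 | 2,6-dimethoxyphenyllithium (formed in the flask) | COc1cccc(OC)c1[Li] | intermediate
4 | 1,3-dimethoxy-2-(3-methylbut-2-enyl)benzene | COc1cccc(OC)c1CC=C(C)C | intermediate
5 | (E)-4-(2,6-dimethoxyphenyl)-2-methylbut-2-enal (formed in the flask) | COc1cccc(OC)c1C/C=C(\C)C=O | intermediate
6 | (E)-4-(2,6-dimethoxyphenyl)-2-methylbut-2-en-1-ol | COc1cccc(OC)c1C/C=C(\C)CO | intermediate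
7 | (E)-[4-(2,6-dimethoxyphenyl)-2-methylbut-2-enyloxy]triisopropylsilane | COc1cccc(OC)c1C/C=C(\C)CO[Si](C(C)C)(C(C)C)C(C)C | intermediate
8 | 3-methoxy-2-[(E)-3-methyl-4-(triisopropylsilyloxy)but-2-enyl]phenol | COc1cccc(O)c1C/C=C(\C)CO[Si](C(C)C)(C(C)C)C(C)C | intermediate
9 | 6-(hydroxymethyl)-3-methoxy-2-[(E)-3-methyl-4-(triisopropylsilyloxy)but-2-enyl]phenol (magnesium salt, formed in the flask; drawn neutral) | COc1ccc(CO)c(O)c1C/C=C(\C)CO[Si](C(C)C)(C(C)C)C(C)C | intermediate
10 | 2-hydroxy-4-methoxy-3-[(E)-3-methyl-4-(triisopropylsilyloxy)but-2-enyl]benzaldehyde | COc1ccc(C=O)c(O)c1C/C=C(\C)CO[Si](C(C)C)(C(C)C)C(C)C | intermediate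
11 | 6-ethenyl-3-methoxy-2-[(E)-3-methyl-4-(triisopropylsilyloxy)but-2-enyl]phenol | COc1ccc(C=C)c(O)c1C/C=C(\C)CO[Si](C(C)C)(C(C)C)C(C)C | intermediate
12 | 2,4-dihydroxybenzaldehyde | O=Cc1ccc(O)cc1O | starting material
13 | 2,4-bis(tert-butyldimethylsilyloxy)benzaldehyde | O=Cc1ccc(O[Si](C)(C)C(C)(C)C)cc1O[Si](C)(C)C(C)(C)C | intermediate
14 | methyl (E)-3-[2,4-bis(tert-butyldimethylsilyloxy)phenyl]prop-2-enoate | COC(=O)/C=C/c1ccc(O[Si](C)(C)C(C)(C)C)cc1O[Si](C)(C)C(C)(C)C | intermediate
15 | (E)-3-[2,4-bis(tert-butyldimethylsilyloxy)phenyl]prop-2-en-1-ol | OC/C=C/c1ccc(O[Si](C)(C)C(C)(C)C)cc1O[Si](C)(C)C(C)(C)C | intermediate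
16 | (E)-3-[2,4-bis(tert-butyldimethylsilyloxy)phenyl]prop-2-enyl methyl carbonate | COC(=O)OC/C=C/c1ccc(O[Si](C)(C)C(C)(C)C)cc1O[Si](C)(C)C(C)(C)C | intermediate
17 | (S)-1-ethenyl-4-methoxy-2-{1-[2,4-bis(tert-butyldimethylsilyloxy)phenyl]prop-2-enyloxy}-3-[(E)-3-methyl-4-(triisopropylsilyloxy)but-2-enyl]benzene | COc1ccc(C=C)c(O[C@@H](C=C)c2ccc(O[Si](C)(C)C(C)(C)C)cc2O[Si](C)(C)C(C)(C)C)c1C/C=C(\C)CO[Si](C(C)C)(C(C)C)C(C)C | intermediate
18 | (S)-2-[2,4-bis(tert-butyldimethylsilyloxy)phenyl]-7-methoxy-8-[(E)-3-methyl-4-(triisopropylsilyloxy)but-2-enyl]-2H-chromene | COc1ccc2c(c1C/C=C(\C)CO[Si](C(C)C)(C(C)C)C(C)C)O[C@H](c1ccc(O[Si](C)(C)C(C)(C)C)cc1O[Si](C)(C)C(C)(C)C)C=C2 | intermediate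
19 | (S)-2-[2,4-bis(tert-butyldimethylsilyloxy)phenyl]-7-methoxy-8-[(E)-3-methyl-4-(triisopropylsilyloxy)but-2-enyl]chromane | COc1ccc2c(c1C/C=C(\C)CO[Si](C(C)C)(C(C)C)C(C)C)O[C@H](c1ccc(O[Si](C)(C)C(C)(C)C)cc1O[Si](C)(C)C(C)(C)C)CC2 | intermediate
20 | morusyunnansin E, (S)-4-{8-[(E)-4-hydroxy-3-methylbut-2-enyl]-7-methoxychroman-2-yl}benzene-1,3-diol | COc1ccc2c(c1C/C=C(\C)CO)O[C@H](c1ccc(O)cc1O)CC2 | target

**Totals**
Total step count: 14.
Longest linear sequence: 10 steps (steps 1–6, then 11–14, from 1,3-dimethoxybenzene); the ring B branch (steps 7–10) joins at step 11.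

**Steps most likely to fail**

Step 11. Both partners are ortho-substituted, so ionisation and attack may be slow. The reaction may also leak to the linear cinnamyl ether, or the electron-rich branched product may re-ionise on the catalyst and lose enantiomeric purity. The fallback sets out from aldehyde 13 and phenol 11 and returns at 17; it makes the C2–O bond by Mitsunobu inversion of a preformed carbinol instead of by allylic substitution.
- CH2=CHMgBr adds to 13 (THF, −78 °C) to give racemic 1-[2,4-bis(tert-butyldimethylsilyloxy)phenyl]prop-2-en-1-ol F1.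
- MnO2 (CH2Cl2) oxidises it to 1-[2,4-bis(tert-butyldimethylsilyloxy)phenyl]prop-2-en-1-one F2.
- Benzeneselenol (PhSeSePh, NaBH4, EtOH, then AcOH) adds in conjugate fashion to give 1-[2,4-bis(tert-butyldimethylsilyloxy)phenyl]-3-(phenylselanyl)propan-1-one F3.
- Corey–Bakshi–Shibata reduction (BH3·SMe2, (S)-methyl oxazaborolidine, THF), with the aryl group as the large substituent, is expected to give (R)-1-[2,4-bis(tert-butyldimethylsilyloxy)phenyl]-3-(phenylselanyl)propan-1-ol F4.
- Mitsunobu coupling with 11 (PPh3, DIAD, toluene, 0 °C) should invert the carbinol to (S)-1-ethenyl-4-methoxy-2-{1-[2,4-bis(tert-butyldimethylsilyloxy)phenyl]-3-(phenylselanyl)propoxy}-3-[(E)-3-methyl-4-(triisopropylsilyloxy)but-2-enyl]benzene F5.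
- H2O2 and pyridine (CH2Cl2, 0 °C to rt) give the corresponding phenylseleninyl compound (selenoxide) F6, whose syn-elimination unveils the vinyl group of 17.

Step 12. Ru–H species may move the allyl-ether double bond into an enol ether, the ether oxygen may hold the alkylidene in an unproductive chelate, closure onto the side-chain alkene may compete, or a slow reaction may let the chromene racemise by ring opening. The fallback sets out from phenol 8 and carbonate 16 and returns at 19; it closes ring C at C4–C4a by sp3–sp2 cross-coupling, so neither metathesis nor alkene reduction is needed.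
- Amine-directed ortho-bromination (NBS, catalytic i-Pr2NH, CH2Cl2, −78 °C, brief) is expected to give 6-bromo-3-methoxy-2-[(E)-3-methyl-4-(triisopropylsilyloxy)but-2-enyl]phenol F7.
- Iridium-catalysed etherification with 16 under the conditions of step 11 gives (S)-1-bromo-4-methoxy-2-{1-[2,4-bis(tert-butyldimethylsilyloxy)phenyl]prop-2-enyloxy}-3-[(E)-3-methyl-4-(triisopropylsilyloxy)but-2-enyl]benzene F8.
- 9-BBN (THF, rt) hydroborates only the terminal vinyl group to give the B-alkyl-9-borabicyclo[3.3.1]nonane F9, which is not isolated.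
- PdCl2(dppf) with aqueous K3PO4 (THF/DMF, 50 °C) effects intramolecular B-alkyl Suzuki–Miyaura coupling to flavan 19.

Step 13. Reduction may be incomplete within the lifetime of the sensitive chromene, or the excess diimide needed may also reduce the side-chain alkene. The fallback sets out from 18 and returns at 19. Stoichiometric diimide is replaced by homogeneous catalytic hydrogenation (H2, 1 atm, RhCl(PPh3)3 5 mol%, benzene–EtOH, rt, dark). Selection then rests on alkene coordination to rhodium, which a trisubstituted alkene resists, and this catalyst should not hydrogenolyse benzylic or allylic C–O bonds. No compound outside the list is made (entry F0).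

**Further compounds**
F1 | step 11 | racemic 1-[2,4-bis(tert-butyldimethylsilyloxy)phenyl]prop-2-en-1-ol | C=CC(O)c1ccc(O[Si](C)(C)C(C)(C)C)cc1O[Si](C)(C)C(C)(C)C
F2 | step 11 | 1-[2,4-bis(tert-butyldimethylsilyloxy)phenyl]prop-2-en-1-one | C=CC(=O)c1ccc(O[Si](C)(C)C(C)(C)C)cc1O[Si](C)(C)C(C)(C)C
F3 | step 11 | 1-[2,4-bis(tert-butyldimethylsilyloxy)phenyl]-3-(phenylselanyl)propan-1-one | O=C(CC[Se]c1ccccc1)c1ccc(O[Si](C)(C)C(C)(C)C)cc1O[Si](C)(C)C(C)(C)C
F4 | step 11 | (R)-1-[2,4-bis(tert-butyldimethylsilyloxy)phenyl]-3-(phenylselanyl)propan-1-ol | O[C@H](CC[Se]c1ccccc1)c1ccc(O[Si](C)(C)C(C)(C)C)cc1O[Si](C)(C)C(C)(C)C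
F5 | step 11 | (S)-1-ethenyl-4-methoxy-2-{1-[2,4-bis(tert-butyldimethylsilyloxy)phenyl]-3-(phenylselanyl)propoxy}-3-[(E)-3-methyl-4-(triisopropylsilyloxy)but-2-enyl]benzene | COc1ccc(C=C)c(O[C@@H](CC[Se]c2ccccc2)c2ccc(O[Si](C)(C)C(C)(C)C)cc2O[Si](C)(C)C(C)(C)C)c1C/C=C(\C)CO[Si](C(C)C)(C(C)C)C(C)C
F6 | step 11 | selenoxide of F5 (phenylseleninyl compound, formed in the flask) | COc1ccc(C=C)c(O[C@@H](CC[Se](=O)c2ccccc2)c2ccc(O[Si](C)(C)C(C)(C)C)cc2O[Si](C)(C)C(C)(C)C)c1C/C=C(\C)CO[Si](C(C)C)(C(C)C)C(C)C
F7 | step 12 | 6-bromo-3-methoxy-2-[(E)-3-methyl-4-(triisopropylsilyloxy)but-2-enyl]phenol | COc1ccc(Br)c(O)c1C/C=C(\C)CO[Si](C(C)C)(C(C)C)C(C)C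
F8 | step 12 | (S)-1-bromo-4-methoxy-2-{1-[2,4-bis(tert-butyldimethylsilyloxy)phenyl]prop-2-enyloxy}-3-[(E)-3-methyl-4-(triisopropylsilyloxy)but-2-enyl]benzene | COc1ccc(Br)c(O[C@@H](C=C)c2ccc(O[Si](C)(C)C(C)(C)C)cc2O[Si](C)(C)C(C)(C)C)c1C/C=C(\C)CO[Si](C(C)C)(C(C)C)C(C)C
F9 | step 12 | (S)-B-alkyl-9-borabicyclo[3.3.1]nonane from hydroboration of F8 (formed in the flask) | COc1ccc(Br)c(O[C@@H](CCB2C3CCCC2CCC3)c2ccc(O[Si](C)(C)C(C)(C)C)cc2O[Si](C)(C)C(C)(C)C)c1C/C=C(\C)CO[Si](C(C)C)(C(C)C)C(C)C
F0 | step 13 | none | none
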